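**Assumption:** one- and two-carbon reagents (MeI, MeLi, CO/MeOH, CH2O, Ac2O) and the MOM group are treated as reagents/protecting group, not starting materials; all are under eight heavy atoms anyway.

## Retrosynthetic overview

1. The target (1R,2S,4aS,8aS; trans-decalin, three methyls cis) comes from MOM removal after forming the C1(decalin)–CH2Ar bond.
2. That bond is made by adding a trans-decalin tertiary radical (from the cesium oxalate of a tertiary carbinol) to the exocyclic CH2 of an in-situ ortho-quinone methide; this sets the benzylic quaternary centre.
3. The carbinol comes from a bicyclic ketone made by methylenecyclohexane annulation: intramolecular enolate alkylation closes ring A (already carrying the exocyclic methylene) onto ring B.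
4. Ring B is purchased as 3-methylcyclohexenone; its quaternary centre is set by catalytic asymmetric conjugate addition of an alkenyl-aluminium from 5-chloropentyne. The ring-fusion and secondary-methyl centres are set by equilibration.
5. The o-quinone methide precursor is built from catechol: mono-MOM, para-bromination, methoxycarbonylation, ortho-hydroxymethylation, acetylation.

## Route

**Step 1**
Reactants: 1 5-chloropent-1-yne; 2 3-methylcyclohex-2-en-1-one
Product: 3 (S)-3-(5-chloropent-1-en-2-yl)-3-methylcyclohexan-1-one
Conditions: 1, DIBAL-H, Ni(dppp)Cl2 (3 mol %), THF, 0→22 °C; then 2, CuCl2·2H2O (5 mol %), chiral sulfonate-NHC·Ag complex (2.5 mol %, enantiomer giving 3S), THF, 22 °C; Rochelle-salt work-up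
Reagents that add atoms: none (DIBAL-H supplies only H)
Why: Ni-catalysed α-selective hydroalumination gives the internal alkenyl-aluminium, which undergoes NHC–Cu-catalysed enantioselective conjugate addition to the β-methyl enone, creating the quaternary stereocentre (S) under catalyst control while the alkyl chloride is untouched.

**Step 2**
Reactants: 3
Product: 4 (5S)-5-(5-chloropent-1-en-2-yl)-2,5-dimethylcyclohexan-1-one (C2 epimer mixture)
Conditions: LDA, THF, −78 °C; MeI, −78→0 °C
Reagents that add atoms: iodomethane, CI
Why: Kinetic enolate alkylation: LDA deprotonates the unhindered C6 rather than the neopentyl C2, and the new methyl configuration does not matter because it is equilibrated in step 3.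

**Step 3**
Reactants: 4
Product: 5 (2S,4aS,8aR)-2,4a-dimethyl-5-methylideneoctahydronaphthalen-1(2H)-one (trans-fused, 2-methyl equatorial)
Conditions: t-BuOK, t-BuOH/THF, 25→45 °C; minor cis-fused isomer separated and re-equilibrated (NaOMe, MeOH)
Reagents that add atoms: none
Why: Methylenecyclohexane annulation by intramolecular enolate alkylation (6-exo-tet; only the enolate toward the neopentyl CH2 can close a six-membered ring); the same alkoxide epimerises both α-centres of the ketone to the expected thermodynamic isomer (trans ring fusion, equatorial methyl), the quaternary centre being fixed.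

**Step 4**
Reactants: 5
Product: 6 methyl (1S,2S,4aS,8aR)-1,2,4a-trimethyl-5-methylidenedecahydronaphthalen-1-yl oxalate (major C1 epimer; C1 configuration is erased in step 10)
Conditions: MeLi, CeCl3, THF, −78 °C; then ClC(O)CO2Me, −78→0 °C
Reagents that add atoms: methyllithium, [Li]C; methyl chlorooxoacetate, COC(=O)C(=O)Cl
Why: Organocerium 1,2-addition (non-basic, so no enolisation or epimerisation) from the equatorial face anti to the axial angular methyl, followed by in-situ O-acylation of the tertiary alkoxide to give the chromatographable mixed oxalate.

**Step 5**
Reactants: 7 catechol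
Product: 8 2-(methoxymethoxy)phenol
Conditions: NaH (1.0 equiv), THF/DMF, 0 °C; MOMCl (1.0 equiv)
Reagents that add atoms: chloromethyl methyl ether, COCCl
Why: Statistical mono-O-alkylation (Williamson) of the symmetric diol; unreacted catechol and bis-ether are easily separated.

**Step 6**
Reactants: 8
Product: 9 4-bromo-2-(methoxymethoxy)phenol
Conditions: NBS, MeCN, 0 °C
Reagents that add atoms: N-bromosuccinimide, O=C1CCC(=O)N1Br
Why: Electrophilic aromatic bromination para to the free hydroxyl, the stronger director, as with guaiacol.

**Step 7**
Reactants: 9
Product: 10 methyl 4-hydroxy-3-(methoxymethoxy)benzoate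
Conditions: Pd(OAc)2, Xantphos, CO (1 atm), Et3N, MeOH/DMF, 80 °C
Reagents that add atoms: carbon monoxide, [C-]#[O+]; methanol, CO
Why: Pd-catalysed methoxycarbonylation of the aryl bromide; the free phenol and the MOM acetal tolerate the basic conditions.

**Step 8**
Reactants: 10
Product: 11 methyl 4-hydroxy-3-(hydroxymethyl)-5-(methoxymethoxy)benzoate
Conditions: 37 % aq. CH2O, NaOH (1.1 equiv), H2O, 40 °C; AcOH quench
Reagents that add atoms: formaldehyde, C=O
Why: Lederer–Manasse ortho-hydroxymethylation of the phenoxide at the only free ortho position; the para-phenoxide deactivates the ester toward saponification.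

**Step 9**
Reactants: 11
Product: 12 methyl 4-acetoxy-3-(acetoxymethyl)-5-(methoxymethoxy)benzoate
Conditions: Ac2O, pyridine, DMAP (cat.), CH2Cl2, 0 °C→rt
Reagents that add atoms: acetic anhydride, CC(=O)OC(C)=O
Why: Exhaustive acetylation gives a bench-stable, masked o-quinone methide precursor (benzylic acetate as leaving group, aryl acetate as trigger).

**Step 10**
Reactants: 6; 12
Product: 13 methyl 4-hydroxy-3-(methoxymethoxy)-5-{[(1R,2S,4aS,8aS)-1,2,4a-trimethyl-5-methylidenedecahydronaphthalen-1-yl]methyl}benzoate
Conditions: 6, CsOH·H2O (1.0 equiv), THF/H2O, rt, evaporate; then 12 (2 equiv), Ir[dF(CF3)ppy]2(dtbbpy)PF6 (2 mol %), K2HPO4 (3 equiv), DME/DMF 3:1, H2O (10 equiv), degassed, blue LEDs, 60 °C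
Reagents that add atoms: none
Why: Proposed new method: saponification gives the cesium tert-alkyl oxalate, which excited Ir(III) oxidises to release 2 CO2 and the tertiary decalinyl radical, while phosphate slowly unmasks the aryl acetate of 12 and 1,4-elimination of acetate gives a low steady-state concentration of the ester-activated o-quinone methide; the nucleophilic radical adds to its unhindered exocyclic CH2 (aromatisation-driven Giese-type addition), the phenoxyl radical is reduced by Ir(II) and protonated, and attack on the equatorial face anti to the axial angular methyl places CH2Ar equatorial and the methyl axial (1R); the exocyclic alkene is inert (only 4-exo/5-endo closures available); closest known chemistry is photoredox Giese coupling of trans-decalin tertiary radicals from cesium oxalates (same facial selectivity) and radical 1,6-addition of tertiary alkyl radicals to para-quinone methides.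

**Step 11**
Reactants: 13
Product: 14 dictyoceratin A, methyl 3,4-dihydroxy-5-{[(1R,2S,4aS,8aS)-1,2,4a-trimethyl-5-methylidenedecahydronaphthalen-1-yl]methyl}benzoate
Conditions: HCl (cat., ca. 0.3 M) in MeOH, 25–40 °C, argon
Reagents that add atoms: none
Why: Acid-catalysed methanolysis of the phenolic MOM acetal; ester exchange is degenerate in MeOH and dilute methanolic HCl should not protonate the 1,1-disubstituted alkene.

## Compound list

1 | 5-chloropent-1-yne | C#CCCCCl | starting material
2 | 3-methylcyclohex-2-en-1-one | CC1=CC(=O)CCC1 | starting material
3 | (S)-3-(5-chloropent-1-en-2-yl)-3-methylcyclohexan-1-one | C[C@]1(C(=C)CCCCl)CCCC(=O)C1 | intermediate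
4 | (5S)-5-(5-chloropent-1-en-2-yl)-2,5-dimethylcyclohexan-1-one (C2 epimers) | C[C@]1(C(=C)CCCCl)CCC(C)C(=O)C1 | intermediate
5 | (2S,4aS,8aR)-2,4a-dimethyl-5-methylideneoctahydronaphthalen-1(2H)-one | C=C1CCC[C@H]2C(=O)[C@@H](C)CC[C@]12C | intermediate
6 | methyl (1S,2S,4aS,8aR)-1,2,4a-trimethyl-5-methylidenedecahydronaphthalen-1-yl oxalate (major C1 epimer) | C=C1CCC[C@H]2[C@@](C)(OC(=O)C(=O)OC)[C@@H](C)CC[C@]12C | intermediate
7 | catechol | Oc1ccccc1O | starting material
8 | 2-(methoxymethoxy)phenol | COCOc1ccccc1O | intermediate
9 | 4-bromo-2-(methoxymethoxy)phenol | COCOc1cc(Br)ccc1O | intermediate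
10 | methyl 4-hydroxy-3-(methoxymethoxy)benzoate | COCOc1cc(C(=O)OC)ccc1O | intermediate
11 | methyl 4-hydroxy-3-(hydroxymethyl)-5-(methoxymethoxy)benzoate | COCOc1cc(C(=O)OC)cc(CO)c1O | intermediate
12 | methyl 4-acetoxy-3-(acetoxymethyl)-5-(methoxymethoxy)benzoate | COCOc1cc(C(=O)OC)cc(COC(C)=O)c1OC(C)=O | intermediate
13 | methyl 4-hydroxy-3-(methoxymethoxy)-5-{[(1R,2S,4aS,8aS)-1,2,4a-trimethyl-5-methylidenedecahydronaphthalen-1-yl]methyl}benzoate | C=C1CCC[C@H]2[C@](C)(Cc3cc(C(=O)OC)cc(OCOC)c3O)[C@@H](C)CC[C@]12C | intermediate
14 | dictyoceratin A | C=C1CCC[C@H]2[C@](C)(Cc3cc(C(=O)OC)cc(O)c3O)[C@@H](C)CC[C@]12C | target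

## Summary

**Total steps:** 11

**Longest linear sequence:** 7 (steps 5–9, then 10 and 11); the decalin branch (steps 1–4) joins at step 10.

**Steps most likely to fail, with fallbacks:**

1. **Step 10** (untested radical/o-quinone methide union; risks are phenoxide quenching of the photocatalyst and o-quinone methide hydration or oligomerisation). Fallback: keep the same tertiary radical but change the acceptor class to the aryl aldehyde N-tosylhydrazone (from Mg-mediated ortho-formylation of 10, O-protection, TsNHNH2). Radical addition to C=N followed by base-induced loss of sulfinate and N2 gives the same C–CH2Ar bond.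

2. **Step 3** (the trans:cis ring-fusion equilibrium of this angular-methyl decalone may be only modestly in favour of trans). Fallback: replace the alkylative closure with an aldol-condensation annulation (TBS-protected pent-4-yn-1-ol in step 1, then deprotection, oxidation and aldol condensation to the ring-fusion enone). Li/NH3 reduction with kinetic enolate protonation anti to the angular methyl then sets the trans fusion.

3. **Step 1** (regioselectivity of the hydroalumination and enantioselectivity with a functionalised α-alkenyl-aluminium). Fallback: swap the roles of the two groups. Install the alkenyl unit first by 1,2-addition/hydrolysis on the enol ether of cyclohexane-1,3-dione to give the 3-alkenyl dienone, then create the quaternary centre by NHC–Cu-catalysed 1,4-addition of MeMgBr.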